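Early in the red run the target rose to 20.3% by 5.00 h and then stopped, with 78.5% of the substrate still there at 15.0 h. The violet and teal runs also levelled off, so I set out M, the final target as a concentration, from the last reading of each run:

- red: substrate 0.14 M, impurity 0.13 mM, target 20.4%, M = 28.6 mM
- violet: substrate 0.22 M, impurity 0.13 mM, target 15.6%, M = 34.3 mM
- teal: substrate 0.10 M, impurity 0.26 mM, target 5.9%, M = 5.90 mM

| setting | red | violet | teal | flask |
|---|---|---|---|---|
| substrate | 0.14 M | 0.22 M | 0.10 M | 0.10 M |
| gas phase | 6.7 mM (held) | 6.7 mM (held) | 6.7 mM (held) | 6.7 mM (held) |
| free catalyst | 93 µM | 93 µM | 93 µM | 93 µM |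
| impurity | 0.13 mM | 0.13 mM | 0.26 mM | 0.13 mM |
| remark | run made earlier | run made earlier | run made earlier |  |
| time |  |  |  | 15 h |

- red (time / h: target / %, substrate / %): 2.50: 17.4, 81.7; 5.00: 20.3, 79.0; 8.00: 20.1, 78.4; 10.0: 20.1, 78.4; 12.0: 20.7, 78.2; 15.0: 20.4, 78.5
- violet (time / h: target / %, substrate / %): 1.00: 6.0, 93.7; 3.00: 13.3, 86.0; 5.00: 14.7, 85.1; 8.00: 15.2, 84.0; 12.0: 15.3, 83.8; 15.0: 15.6, 84.1
- teal (time / h: target / %, substrate / %): 1.33: 6.2, 93.3; 4.00: 6.4, 93.8; 8.00: 6.2, 93.7; 10.0: 6.4, 93.6; 15.0: 5.9, 93.3

(each reading ± 0.3 percentage points)

1. target at 15 h, in percent of the substrate charged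
2. the change that raises the amount of target at 15 h, in percent of the substrate charged most ("none" if none brings more than 2 percentage points) (south-west / east / north-west / none)
3. amount of target at 15 h, in percent of the substrate charged, after east

- south-west: doubling the transfer coefficient of the gas phase, all else as stated
- east: doubling the saturation concentration of gas phase, all else as stated
- north-west: doubling the amount of free catalyst, all else as stated

- what was read earlier has a scatter of 0.3 percentage points, one standard deviation
- at the start none of the gas phase is in solution

I read red against violet first, since they carry the flask's impurity. Two plain cases mark the scale: a fixed amount of target whatever the charge, and a fixed percentage of the charge. Let n be the charge exponent, the power of the substrate charge that M follows with impurity, catalyst and gas held fixed, so the first case has n = 0 and the second n = 1. Violet held 1.57 times red's substrate and gave 1.20 times its M, so n = 0.406.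

Carried down from red to 0.10 M, this gave me M = 24.9 mM for the flask, or 24.9%. The teal row stays off this line: with twice the flask's impurity, it made a quarter of that M.

The forecast put the flask at 24%, from 18% to 28%, so my figure stood higher. It chose east, with 44% after it, from 32% to 52%, and of the plateau it said “the catalyst dies; the plateau measures its lifetime”. My exponent held the catalyst and gas fixed, so it gave me no figure for those changes.

The flask gave 24.8%, and 45.3% after east. The best change was north-west, which gained 52 percentage points, more than east with 20 points or south-west with 12 points.

    substrate + dissolved gas + free catalyst → free catalyst + target (k = 2760 /M²/s)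
    free catalyst + impurity → spent catalyst (k = 9.97 /M/s)
    target + free catalyst ⇌ isomer of the product + free catalyst, rate k3*[free catalyst]*[target] forward; the back reaction follows from the equilibrium constant (K = 0.295, k = 1.90 /M/s)
    gas phase ⇌ dissolved gas, rate k4*(csat - [dissolved gas]) (kL = 6.63 × 10⁻⁴ /s)

The flask had come to rest. At 7.50 h the spent catalyst stood at >99.9% of the catalyst charged, the free catalyst at 0%, and the target at 24.8%. At 150 h the target still stood at 24.8% and the substrate at 73.9%, so ten times the time changed nothing. The flask's M is therefore an end value, and the red reading against the flask gives n = 0.418.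

For the neighbour charged with 0.17 M of substrate, n gave M = 30.9 mM, or 18.2%. The computed neighbour gave 18.1%.

The runs were computed for an exercise; noise was put on by code.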